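Readings and results were computed on assumed constants; scatter was added.

At early times a flask shows its pace, so read the pace first. In the flask asked about, substrate at 0.050 M stands closed and stirred at constant temperature for 4.0 d, turning into ring and open dimer. Friday's and Tuesday's runs show the same substrate at other charges.

| flask | substrate | remark | time |
|---|---|---|---|
| Friday's | 0.025 M | run made earlier |  |
| Tuesday's | 0.10 M | run made earlier |  |
| flask | 0.050 M |  | 4.0 d |

| run | time / d | substrate / % | ring / % | open dimer / % |
|---|---|---|---|---|
| Friday's | 0.417 | 0.9 | 69.6 | 24.4 |
| Friday's | 1.25 | 0 | 70.3 | 25.1 |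
| Friday's | 2.00 | 0.4 | 69.7 | 24.5 |
| Friday's | 3.00 | 0.7 | 69.3 | 24.3 |
| Friday's | 5.00 | 0 | 68.8 | 23.0 |
| Tuesday's | 1.04 | 0 | 38.6 | 37.6 |
| Tuesday's | 2.08 | 0.4 | 38.1 | 37.6 |
| Tuesday's | 3.00 | 0.9 | 38.1 | 38.7 |
| Tuesday's | 4.00 | 0 | 38.0 | 37.9 |
| Tuesday's | 5.00 | 0 | 37.9 | 38.8 |

(each reading ± 0.5 percentage points)

- the state of affairs at 4.0 d: stopped, and by what, or still going (forward and back rates have come level / all of the substrate has reacted / it is still moving)
- conversion of substrate at 4.0 d
- amount of ring at 4.0 d, in percent of the substrate charged
- amount of open dimer at 4.0 d, in percent of the substrate charged

- percentages count the substrate that a species holds: one open dimer counts as two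
- the numbers in the tables scatter by 0.5 percentage points (one standard deviation)
- the reaction counts as stopped when no species that holds the substrate changes by six tenths of a point or more over the second half of the time

Friday's first reading has substrate at 0.9 % after 0.417 d. That is 6.80 halvings, so the mean half-life read there is 0.0614 d, with the scatter of so small a reading. Ring stands near 69.3 % in Friday's run but 38.1 % in Tuesday's, so you take substrate to have one way out whose rate goes with c(substrate) and another whose rate goes with its square. Each halving of c(substrate) then cuts the first rate by a factor of 2 and the second by 4. A back step could hold the rate up, but Tuesday's last substrate reading is 0 %, with a scatter of 0.5 percentage points.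

The asked flask starts at twice Friday's charge, so its rate per substrate is no lower and 0.0614 d is a long estimate. The time allowed holds 65.2 half-lives, and this count of half-lives is what you carry. Each of them cuts the rate of loss by a factor of at least 2; 6.80 halvings took Friday's substrate to 0.9 %, and the asked flask has far more of them, so you expect full conversion. The count says nothing of the split between ring and open dimer.

The forecast gave all of the substrate has reacted, conversion 100 %, ring 53 % and open dimer 34 %, holding that “this is kinetic partition and not balance”. The flask gives all of the substrate has reacted, conversion 100 %, ring 54.1 % and open dimer 32.3 %.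

    substrate → ring (k = 1.50 × 10⁻⁴ s⁻¹)
    2 substrate → open dimer (k = 0.00270 L mol⁻¹ s⁻¹)
    substrate + open dimer → open trimer (k = 0.00199 L mol⁻¹ s⁻¹)

The asked flask has come to rest early: substrate is down to 2.25 % of its charge by 0.200 d, which is 3.26 of your 65.2 half-lives. Left until 40.0 d, it shows ring 54.1 % and open dimer 32.3 %, the same printed figures as at 4.0 d. The scheme has no back step, which is kinetic control.

A neighbour flask charged with 0.20 M lies above Friday's charge, so the count there is again at least 65.2 half-lives and you expect no substrate in sight. Computed, 0 % of its charge is left at 4.0 d.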